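The earlier runs and the new flask are calculated with constants of no real substance.

**Easy step.** Take the last teal reading and divide the product by the catalyst charged: 33% of 0.0061 M, over 1.8 mM, gives 1.12. Call these moles of product per mole of catalyst charged, at 4.00 h, the turnover count.

| setting | teal | ochre | Tuesday's | Thursday's | Monday's |
|---|---|---|---|---|---|
| substrate | 0.0061 M | 0.026 M | 0.0050 M | 0.010 M | 0.020 M |
| partner | 0.012 M (in portions, 4) | 0.012 M (in portions, 4) | 0.0120 M (in portions, 4) | 0.0120 M (in portions, 4) | 0.0120 M (in portions, 4) |
| free catalyst | 1.8 mM | 1.8 mM | 1.8 mM | 1.8 mM | 1.8 mM |
| added ligand | 1.2 mM | 1.2 mM | 1.2 mM | 1.2 mM | 1.2 mM |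
| remark | run made earlier; portions every 1.0 h | run made earlier; portions every 1.0 h | the portions of partner follow each other after 1.0 h, the first at the start | the portions of partner follow each other after 1.0 h, the first at the start | the portions of partner follow each other after 1.0 h, the first at the start |
| time |  |  | 4.0 h | 4.0 h | 4.0 h |

- teal (time / h: product / %, substrate / %): 1.00: 1, 90; 2.00: 13, 80; 3.00: 21, 69; 4.00: 33, 59
- ochre (time / h: product / %, substrate / %): 0.333: 2, 100; 0.667: 2, 100; 1.50: 1, 99; 4.00: 10, 88

(each reading ± 2 percentage points)

- steps that have been proposed: substrate + catalyst intermediate B -> catalyst intermediate C; catalyst intermediate A <-> by-product + catalyst intermediate B; free catalyst + added ligand <-> idle complex; catalyst intermediate C -> catalyst intermediate D; catalyst intermediate D -> free catalyst + product; partner + free catalyst -> catalyst intermediate A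
- "hardly changes" means that all values lie within two and a half points (for a concentration: within two and a half percent of the largest)

- amount of product at the end, in percent of the substrate charged for Tuesday's, Thursday's, Monday's, in this order
- how that number moves from the first to the last of them (rises, then falls / falls all the way / falls, then rises / hardly changes / rises all the way)

**Teal ledger.** Substrate is the limiting reagent in teal, since its 0.0061 M is less than the 0.012 M of partner. Enter 3.60 mM as substrate left in teal and 2.01 mM as teal's product. Close teal's books with a remainder, which carries the scatter of the readings, of 0.488 mM. The proposed steps can hold this on the catalyst as intermediates C and D, and it is less than the 1.8 mM charged.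

**Ochre ledger.** In ochre, partner is the smaller charge. Enter 22.9 mM as substrate left in ochre and 2.60 mM as ochre's product, with a read remainder of 0.520 mM. Ochre's count is 1.44. So 4.26 times the substrate moved the count by 0.320, about the 0.289 that one scatter of an ochre reading is worth.

**My reckoning.** Turn the count back into a yield: multiply it by [catalyst] and divide by [substrate]. Put teal's count on Tuesday's flask, which gives 40.3%. Put the mean of the two counts on Thursday's, which gives 23.1%, and ochre's count on Monday's, which gives 13.0%.

**The forecast.** It reads 38%, 22% and 12.5%, so the yield falls all the way, on the ground that “A fourfold increase in substrate therefore barely changes the absolute output”. Its first figure stands below mine, and so do its second and third.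

**The flasks.** They give 37.8%, 23.4% and 12.9%, and the yield falls all the way.

    substrate + catalyst intermediate B → catalyst intermediate C (k = 470 M⁻¹ h⁻¹)
    catalyst intermediate A ⇌ by-product + catalyst intermediate B (K = 0.0190 M, k = 4.40 h⁻¹)
    free catalyst + added ligand ⇌ idle complex (K = 1100 M⁻¹, k = 650 M⁻¹ h⁻¹)
    catalyst intermediate C → catalyst intermediate D (k = 10.0 h⁻¹)
    catalyst intermediate D → free catalyst + product (k = 1.40 h⁻¹)
    partner + free catalyst → catalyst intermediate A (k = 350 M⁻¹ h⁻¹)

**Counting again.** Tuesday's flask counts 1.05 against teal's 1.12, and Monday's counts 1.43 against ochre's 1.44, so 4.00 times the substrate gave 1.36 times the count. Intermediate C goes on with a rate constant of 10 h⁻¹, larger than the 1.4 h⁻¹ of intermediate D, and at 4.00 h Monday's flask holds 5.31% of its catalyst as intermediate C against 37.3% as intermediate D. At that moment this last share times 1.4 h⁻¹ has the count growing at 0.522 h⁻¹ in Monday's flask, against 0.360 h⁻¹ in Tuesday's.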